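The numbers in the tables are simulated with made-up constants; noise was put on by code.

A small charge of G leaves L standing still: in Monday's run, with G below two per J, L reads 5.8% at 1.50 h and 5.5% at 5.00 h, whereas Thursday's L falls from 34.0% to 6.7%.

| setting | Monday's | Thursday's | epsilon | delta | alpha |
|---|---|---|---|---|---|
| J | 0.10 M | 0.10 M | 0.10 M | 0.10 M | 0.10 M |
| G | 0.068 M | 0.37 M | 0.0500 M | 0.250 M | 0.300 M |
| remark | run made earlier | run made earlier |  |  |  |
| time |  |  | 6.0 h | 6.0 h | 6.0 h |

- Monday's (time / h: L / %): 0.333: 1.8; 1.00: 5.4; 1.50: 5.8; 2.50: 5.7; 4.00: 4.7; 5.00: 5.5; 6.00: 7.6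
- Thursday's (time / h: L / %): 0.333: 25.4; 1.00: 34.0; 1.50: 30.7; 2.50: 23.6; 4.00: 13.1; 5.00: 9.1; 6.00: 6.7

(each reading ± 1 percentage point)

- what was read earlier has a scatter of 1 percentage point, one standard deviation

* how much L is there at the end, in percent of the J charged: for each flask in turn (epsilon, delta, alpha)

L has two ligands exchanged, so the balance of G starts by setting aside two G per J. For delta that leaves 0.500: the surplus s, the G charged beyond two per J, counted per J charged. Alpha has 1.00, Thursday's run 1.70, and Monday's run and epsilon have a negative s, with G as limiting reagent.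

The first way to delta's end uses Thursday's late fall, which reads as a constant of 0.360 h⁻¹. Run back to zero time, it gives a top of 58.0%. Kept unchanged, that constant leaves 6.70% in delta. Monday's run exposes the flaw: the same constant predicts 1.65% at 5.00 h, less than the reading of 5.5%. So my reckoning treats the constant as pseudo-first-order and scales it with s, giving 30.7% for delta and 16.3% for alpha.

The second way is the balance itself. If a share s of the J charged takes a third G and the remainder stands as L in the proportion of the top, delta comes to top times one minus s, or 29.0%; this is my estimate for a surplus fully spent, not a floor. It lies near the scaled figure, but both rest on the top and on s, so the closeness checks nothing. For alpha the same subtraction gives zero while the scaled figure does not; the balance carries no time, so my reckoning stays with the scaled figures. For epsilon, scaling Monday's plateau by the square of the G charges gives 3.14%.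

The forecast differs from my reckoning, giving 4%, 6.3% and 6.6%, on the ground that the decay “shows no obvious dependence on G”.

The flasks give 3.49% for epsilon, 30.6% for delta and 19.7% for alpha.

    J + G → D + X (k = 0.00700 M⁻¹ s⁻¹)
    X + G → D + L (k = 0.00340 M⁻¹ s⁻¹)
    2 J → Z (k = 1.20 × 10⁻⁵ M⁻¹ s⁻¹)
    L ⇌ E (K = 0.700, k = 0.00660 s⁻¹)
    L + G → Q (k = 0.00160 M⁻¹ s⁻¹)

In delta, L passes to E with a forward half-life of 1.8 min, shorter than the 0.48 h of L going to Q with G. Q holds a third G and X one fewer than L, so, with J and Z, 0.0678% and 0.0845% in delta, set aside, Q minus X plus the G left, all per J charged, should return s. Delta at 6.00 h has Q 42.3%, X 5.49% and G 5.38% of its own charge, which sum to 0.503 against s of 0.500. Alpha's Q 65.6%, X 0.787% and G 11.8% sum to 1.00 against 1.00.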